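Locants without primes refer to ring A (the dihydrobenzofuran that carries the styryl group), primed locants to ring B. RB stands for the ring B unit (2R,3R)-7-(benzyloxy)-3-[3,5-bis(benzyloxy)phenyl]-2-[4-(benzyloxy)phenyl]-2,3-dihydro-1-benzofuran-5-yl.

## The problem

The target is a heptaphenol in which two trans-2-(4-hydroxyphenyl)-3-aryl-2,3-dihydrobenzofurans are joined by one bond, from C3 of ring A to C5' of ring B. Ring A carries a (Z)-4-hydroxystyryl group at C4, next to the C3 methine, so every bond made to C3 is formed between two ortho-substituted positions of a 1,2,3,5-tetrasubstituted arene. There are four stereocentres in two pairs, (2S,3S) in ring A and (2'R,3'R) in ring B. The flat ring B arene lies between the pairs, so neither can steer the other and each needs its own absolute control. Within a pair the trans arrangement is the stable one, but only the 4-oxybenzylic ether carbons C2 and C2' can be equilibrated (acid, through the ring-opened benzylic cation); C3 and C3' cannot, so these two carbons must be set correctly the first time. The fragile elements are the Z-stilbene (isomerised by acid, light and radicals, saturated by hydrogenolysis), the benzylic aryl ether bonds O1–C2 and O1'–C2', and seven phenols that must be freed at the end without hot acid or hydrogen. The opening lies in ring B: the aryl ether bond O1'–C7a' is para to C5'. A carboxyl group at C5' therefore activates a fluoride at C7a' towards displacement by the C2' oxygen and later becomes C3 of ring A, while C3' is the alpha carbon of an aryl ketone at C2' and stays configurationally mobile until that carbonyl is reduced.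

## Retrosynthesis

**Unmasking, 25 from 24.** The seven O–CH2Ph bonds are cut last. Methyl ethers would need BBr3 at temperatures where a 2-(4-oxyphenyl)dihydrobenzofuran ionises at C2 and a Z-stilbene isomerises or cyclises onto a neighbouring arene, and hydrogenolysis would saturate the olefin. Benzyl ethers cleaved by BCl3 with pentamethylbenzene at −78 °C are the mildest choice with precedent for polyphenols that contain trans-2,3-diaryldihydrobenzofurans, so every phenol is carried as a benzyl ether from the start. The forward step must go to completion at seven sites and leave the olefin geometry alone.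

**Styryl group, 24 from 23, 23 from 21 and 22.** The C=C bond is traced to an alkyne and the C4–C(sp) bond to aryl bromide 21 and commercial alkyne 22. A Wittig reaction at a C4 aldehyde would give E/Z mixtures, and an ortho alkenyl or alkynyl group cannot be present while a carbene is generated at C3, since it would add to the π bond. Bromine is the one C4 substituent that survives an aryllithium at −78 °C, hydrazine and a rhodium carbene, so the unsaturation is added after ring A is closed and the Z geometry comes from syn semi-hydrogenation.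

**Ring A, 21 from 20, 20 from 18, 18 from 17.** The C2–C3 bond is cut. Ring A then becomes diaryl ketone 17, whose carbonyl carbon is C3 and whose ortho oxygen carries the 4-(benzyloxy)benzyl group that supplies C2 and its aryl group. Hydrazone 18 is oxidised to a diazo compound, and a chiral dirhodium carboxylate turns this into a donor/donor carbene that inserts into the benzylic C–H bond. Closing O1–C2 or O1–C7a instead would require an acyclic C2–C3 pair built with full control beside ring B, and C7a has no activating group para to it, so the ring B tactic cannot be repeated. A C3–C3a cut leads to Friedel–Crafts chemistry without absolute control. The insertion sets C3 by catalyst control and should give the cis ring kinetically; acid equilibration at C2 (20 to 21) then gives trans without touching C3. The precursor has no stereocentre in its ring A half.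

**Ring A oxygen pattern, 17 from 15 and 16.** The O–C7a aryl ether bond is cut. The ketone that will become the carbene also activates its ortho position, so a fluorine there is displaced by the alkoxide of commercial alcohol 16. This tells the two ring A oxygens apart without protecting-group steps: the C6 oxygen is a benzyl ether from the beginning and the C7a oxygen arrives together with C2. It also removes the fluorine before hydrazine is used, which matters because an ortho-fluoro ketone would close an indazole.

**Joining the halves, 15 from 11 and 13 (through 14), 11 from 10, 13 from 12.** The C3–C3a bond is cut. The carbonyl carbon of 15 is the carboxyl carbon of ring B ester 10, so ring A must be the nucleophile. In 13 the hydrogen between fluorine and bromine is the most acidic, so LiN(iPr)2 should give aryllithium 14 at exactly the carbon that becomes C3a. Weinreb amide 11 stops the addition at the ketone. Phenol 12 is commercial.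

**Ring B, 10 from 8 (key disconnection).** The O1'–C7a' bond is cut and C2' is returned to the ketone level. Precursor 8 has one stereocentre, and that one is labile. The forward step must funnel both enantiomers of 8 into alcohol 9 and then close the ring by displacement of fluoride para to the ester. An O1'–C2' closure would need both centres fixed in an open chain, and a second carbene insertion would not use the para ester at all. The demanding point is that the hydride transfer must tell the two alpha-aryl groups apart. Acid can later correct C2' but never C3', so the reduction has to deliver 3'R; equilibrating a cis/trans mixture would turn the cis isomer into the enantiomeric trans series. The catalyst enantiomer is chosen for C3', and any cis ester is separated as a diastereomer at the stage of 10.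

**Ketone 8 from 7 and 4, 7 from 5 and 6.** The C3'–C3a' bond and then the other alpha-aryl bond are cut, giving two successive palladium-catalysed alpha-arylations of commercial acetophenone 5. The electron-rich bromide 6 goes on first, with a strong base and no sensitive groups present. The ester- and fluorine-bearing bromide 4 goes on last under K3PO4. A Friedel–Crafts route to deoxybenzoin 7 is ruled out by the benzyl ethers.

**Bromide 4 from 3, 3 from 1.** The C5–O bond of the benzoate is cut. Metalation of a 4-fluoro-3-alkoxybenzoate would take place between the ester and the alkoxy group, not beside fluorine, so introducing bromine that way was rejected. The bromine is bought in place (1), and the oxygen is introduced by sterically controlled C–H borylation and oxidation at C5, the only position without a large ortho neighbour.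

## Roads not taken

**Alternative 1:** Ring A is written de novo. The cut runs through the ring A benzene (C7a–C7 and C5–C6). Heating cyclobutenone A1 with silyloxyalkyne A2 should give, by ring opening to a vinylketene, (2+2) addition, second ring opening and 6π electrocyclisation, the fully substituted phenol A3.
- Merits: every ring A substituent is placed unambiguously, the two ring A oxygens emerge differentiated (free phenol at C7a, silyl ether at C6), the alkyne for the Z-olefin is already there, and no crowded ketone, hydrazone or carbene is needed. In these respects it is better than the chosen plan.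
- Weak points: A1 must already hold the open-chain C2–C3 pair and the whole of ring B on a strained, heat- and base-sensitive four-membered ring. The anti relation of the two open-chain centres has to be set by a separate method beside a stereogenic, enolisable cyclobutenone carbon. Ring B still has to be made by some other route first. The last ring closure (phenol onto the silyloxy-bearing benzylic carbon) must be steered to trans.
- Comparison: the chosen plan sets against this a convergent assembly from simple aromatic halides, ring A oxygen differentiation by one fluoride displacement (15 to 17), and two catalytic asymmetric steps of known type.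

**Alternative 2:** The cut is C3–C3a of ring A, made by ring contraction. Near-UV irradiation of diazoflavanone A4 in an alcohol should trigger a Wolff rearrangement in which the ring A carbon migrates to C3, and the ketene is trapped as ester A5, which an alkoxide equilibrates to trans.
- Merits: C2 comes from an enantioenriched flavanone, and the chlorine at C4 is in place from the outset. C3 becomes the alpha carbon of an ester, so trans is reached by base at C3 and not by acid at C2. That is a cleaner thermodynamic handle than the acid equilibration used in step 12.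
- Weak points: A5 carries an ester where the target has the ring B arene. The C3–C5' bond would have to be made by replacing a carboxyl carbon (radical decarboxylative arylation, or building the ring B benzene from the ester), with the C3 configuration then resting on substrate control alone. Diazo transfer to a flavanone under base risks retro-oxa-Michael opening and loss of the C2 configuration. The hindered aryl chloride is a poorer partner for the later alkynylation than bromide 21.
- Comparison: the chosen plan makes C3 from the ring B carboxyl carbon directly, so the C3–C5' bond exists before ring A is closed.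

**Alternative 3:** The 3,5-dihydroxyphenyl ring on C3' is built last. Mild aqueous base should fold triketo ester A6 by aldol addition of its C2 methylene to the C7 ketone and dehydration to resorcylate A7.
- Merits: when C2'/C3' are set, C3' bears an acyl group and not a second aryl group. The discrimination between two alpha-aryl groups, the weakest point of the chosen key step, does not arise, and C3' can be equilibrated by base. The bromide at C5' would let ring B act as the nucleophile towards a salicylaldehyde-type ring A partner whose oxygens are differentiated by hydrogen bonding. These are real advantages.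
- Weak points: A6 is a fragile polycarbonyl chain with competing Claisen and pyrone cyclisation modes. C3' is alpha to a ketone with the ring oxygen in the beta position, so the base that folds the chain can also open ring B by elimination. The extra ester on the new ring must be removed. The ring B core with a carboxyl group at C3' and the chain extension both need additional steps.
- Comparison: the chosen plan takes this ring from a commercial bromide (6), confines the stereochemical risk to one step, and allows the diastereomers to be separated at 10.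

Key step: step 5

## Route

The enantiomer of Rh2(PTAD)4 that delivers the 3S centre in step 11 is fixed in a first screen on this substrate.

Step 1
Reactants: 1 methyl 3-bromo-4-fluorobenzoate
Product: 3 methyl 3-bromo-4-fluoro-5-hydroxybenzoate, via pinacol boronate 2 (not isolated)
Conditions: [Ir(OMe)(cod)]2 (cat.), dtbpy, B2pin2, THF, 80 °C; then KHSO5 (as 2KHSO5·KHSO4·K2SO4), acetone/H2O, rt
Reagents that add atoms: bis(pinacolato)diboron, CC1(C)OB(OC1(C)C)B1OC(C)(C)C(C)(C)O1; potassium peroxymonosulfate KHSO5, [K+].OOS(=O)(=O)[O-]
Why: Sterically governed iridium-catalysed aromatic C–H borylation: C2 lies between bromine and the ester and C6 is ortho to the ester, so only C5, whose one neighbour is the small fluorine, should react. The boronate is oxidised in the same flask to the phenol (borylation–oxidation), which leaves the ester and the bromide untouched.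

Step 2
Reactants: 3 methyl 3-bromo-4-fluoro-5-hydroxybenzoate
Product: 4 methyl 3-(benzyloxy)-5-bromo-4-fluorobenzoate
Conditions: BnBr, K2CO3, acetone, 50 °C
Reagents that add atoms: benzyl bromide, BrCc1ccccc1
Why: Williamson ether synthesis; O-alkylation of the phenoxide is far faster than its attack on the activated C–F carbon of a second molecule at this temperature.

Step 3
Reactants: 5 1-[4-(benzyloxy)phenyl]ethan-1-one; 6 1,3-bis(benzyloxy)-5-bromobenzene
Product: 7 1-[4-(benzyloxy)phenyl]-2-[3,5-bis(benzyloxy)phenyl]ethan-1-one
Conditions: Pd2(dba)3 (cat.), Xantphos, NaOtBu, toluene, 70 °C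
Reagents that add atoms: none
Why: Palladium-catalysed alpha-arylation of an aryl methyl ketone enolate; the wide-bite-angle ligand and a small excess of 5 favour mono-arylation.

Step 4
Reactants: 7 1-[4-(benzyloxy)phenyl]-2-[3,5-bis(benzyloxy)phenyl]ethan-1-one; 4 methyl 3-(benzyloxy)-5-bromo-4-fluorobenzoate
Product: 8 methyl 3-(benzyloxy)-5-{1-[3,5-bis(benzyloxy)phenyl]-2-[4-(benzyloxy)phenyl]-2-oxoethyl}-4-fluorobenzoate (racemate)
Conditions: Pd2(dba)3 (cat.), Xantphos, K3PO4, toluene, 80 °C
Reagents that add atoms: none
Why: Second palladium-catalysed alpha-arylation, now of the more acidic deoxybenzoin, for which the weak base K3PO4 suffices and spares the methyl ester. Oxidative addition occurs at C–Br and not at C–F, and the non-polar medium keeps enolate attack on the C–F carbon slow. The new stereocentre is left racemic on purpose.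

Step 5
Reactants: 8 methyl 3-(benzyloxy)-5-{1-[3,5-bis(benzyloxy)phenyl]-2-[4-(benzyloxy)phenyl]-2-oxoethyl}-4-fluorobenzoate (racemate)
Product: 10 methyl (2R,3R)-7-(benzyloxy)-3-[3,5-bis(benzyloxy)phenyl]-2-[4-(benzyloxy)phenyl]-2,3-dihydro-1-benzofuran-5-carboxylate, via fluoro alcohol 9 (not isolated)
Conditions: RuCl[(R,R)-TsDPEN](p-cymene) (cat.), HCO2H/NEt3 (5:2), DMF, 40 °C; then K2CO3, DMSO, 70 °C
Reagents that add atoms: none
Why: Under NEt3 the alpha-hydrogen of 8, flanked by two aryl groups and the carbonyl, exchanges faster than the ketone is reduced, so both enantiomers of 8 are open to the catalyst (dynamic kinetic resolution). The 18-electron ruthenium hydride formed from RuCl[(R,R)-TsDPEN](p-cymene) and formate passes hydride and the N–H proton to the carbonyl in one outer-sphere event; the face is fixed by the CH/π contact between the cymene ligand and the 4-(benzyloxy)phenyl group of the ketone, which gives the 2R carbinol. Of the two alpha-epimers the faster one should be the one that can hold its larger and more electron-poor alpha-aryl group, the ortho-fluorinated 1,2,3,5-tetrasubstituted ring, anti to the incoming hydride (Felkin–Anh arrangement), which makes the diaryl carbon R and gives (1R,2R)-9. K2CO3 in DMSO then forms the alkoxide, which attacks the C–F carbon in a 5-exo-trig addition to a Meisenheimer intermediate stabilised by the para ester, and loss of fluoride forms O1'–C7a' and closes the ring B dihydrofuran. Neither sp3 carbon is a reacting centre in the closure, so both configurations are retained and the (1R,2R) alcohol maps onto the trans (2R,3R) ring. The closest known reaction type is Noyori–Ikariya transfer hydrogenation of racemising alpha-aryl ketones followed by intramolecular SNAr etherification. The selectivity the step needs is the discrimination between the two alpha-aryl groups, which rests on the ortho fluorine and the denser substitution of the benzoate ring; since C3' cannot be corrected later, any cis ester is removed here as a separable diastereomer and is not equilibrated. Base is added only after the ketone is consumed, so that the enolate of 8 cannot displace fluoride and form a benzofuran.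

Step 6
Reactants: 10 methyl (2R,3R)-7-(benzyloxy)-3-[3,5-bis(benzyloxy)phenyl]-2-[4-(benzyloxy)phenyl]-2,3-dihydro-1-benzofuran-5-carboxylate
Product: 11 (2R,3R)-7-(benzyloxy)-3-[3,5-bis(benzyloxy)phenyl]-2-[4-(benzyloxy)phenyl]-N-methoxy-N-methyl-2,3-dihydro-1-benzofuran-5-carboxamide
Conditions: MeNH(OMe)·HCl, iPrMgCl, THF, −15 °C
Reagents that add atoms: N,O-dimethylhydroxylamine hydrochloride, CNOC.Cl
Why: Direct aminolysis of the ester by the chloromagnesium amide gives the Weinreb amide; the benzhydrylic C3'–H is not acidic enough to be touched, so both stereocentres persist.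

Step 7
Reactants: 12 3-bromo-5-fluorophenol
Product: 13 1-(benzyloxy)-3-bromo-5-fluorobenzene
Conditions: BnBr, K2CO3, acetone, 50 °C
Reagents that add atoms: benzyl bromide, BrCc1ccccc1
Why: Williamson ether synthesis on a simple phenol.

Step 8
Reactants: 13 1-(benzyloxy)-3-bromo-5-fluorobenzene; 11 (2R,3R)-7-(benzyloxy)-3-[3,5-bis(benzyloxy)phenyl]-2-[4-(benzyloxy)phenyl]-N-methoxy-N-methyl-2,3-dihydro-1-benzofuran-5-carboxamide
Product: 15 [4-(benzyloxy)-2-bromo-6-fluorophenyl](RB)methanone, via aryllithium 14 (not isolated)
Conditions: LiN(iPr)2, THF, −78 °C; then 11, −78 °C; aq. NH4Cl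
Reagents that add atoms: none
Why: Ortho-lithiation by LiN(iPr)2 at the most acidic ring hydrogen, the one flanked by fluorine and bromine. The 2,6-dihaloaryllithium is kept at −78 °C so that it does not lose lithium halide to an aryne. It adds once to the Weinreb amide, whose chelated tetrahedral intermediate prevents a second addition.

Step 9
Reactants: 15 [4-(benzyloxy)-2-bromo-6-fluorophenyl](RB)methanone; 16 [4-(benzyloxy)phenyl]methanol
Product: 17 [4-(benzyloxy)-2-{[4-(benzyloxy)phenyl]methoxy}-6-bromophenyl](RB)methanone
Conditions: 16, NaH, THF, 0 °C; then 15, DMF, 0 °C to rt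
Reagents that add atoms: none
Why: Nucleophilic aromatic substitution (addition–elimination) of the fluoride ortho to the ketone carbonyl by the benzylic alkoxide; fluoride leaves far more readily than bromide, which is kept for step 13. The reaction is run cold so that hydride transfer from the alkoxide to the ketone does not compete.

Step 10
Reactants: 17 [4-(benzyloxy)-2-{[4-(benzyloxy)phenyl]methoxy}-6-bromophenyl](RB)methanone
Product: 18 hydrazone of 17, [4-(benzyloxy)-2-{[4-(benzyloxy)phenyl]methoxy}-6-bromophenyl](RB)methanone hydrazone (E/Z mixture)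
Conditions: N2H4·H2O (excess), AcOH (cat.), n-BuOH, 110 °C
Reagents that add atoms: hydrazine hydrate, NN.O
Why: Acid-catalysed condensation to the hydrazone, run under forcing conditions because the carbonyl has two ortho substituents on one side. The ortho fluorine was replaced in step 9, so no indazole can form, and the aryl bromide does not react with hydrazine without a metal catalyst.

Step 11
Reactants: 18 hydrazone of 17
Product: 20 (2R,3S)-6-(benzyloxy)-2-[4-(benzyloxy)phenyl]-4-bromo-3-(RB)-2,3-dihydro-1-benzofuran, via diazo compound 19 (not isolated)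
Conditions: MnO2, CH2Cl2, 0 °C; filter; Rh2(PTAD)4 (cat., enantiomer that gives the required 3S configuration), CH2Cl2, 0 °C to rt
Reagents that add atoms: none
Why: MnO2 dehydrogenates the hydrazone to the diaryldiazomethane, and the chiral divalent-rhodium carboxylate converts it into a donor/donor carbene that inserts into the benzylic C–H bond of the ortho ArCH2O group (intramolecular 1,5 C–H insertion), forming C2–C3 and closing ring A. The catalyst sets C3 as S, and the kinetic cis relation of this reaction type gives 2R. The other benzyl ethers are out of reach of the carbene and the bromine is inert to it.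

Step 12
Reactants: 20 (2R,3S)-6-(benzyloxy)-2-[4-(benzyloxy)phenyl]-4-bromo-3-(RB)-2,3-dihydro-1-benzofuran
Product: 21 (2S,3S)-6-(benzyloxy)-2-[4-(benzyloxy)phenyl]-4-bromo-3-(RB)-2,3-dihydro-1-benzofuran
Conditions: CF3CO2H, CH2Cl2 (dilute), 0 °C to rt
Reagents that add atoms: none
Why: Acid-mediated epimerisation: the O1–C2 bond ionises reversibly to a 4-alkoxybenzylic cation that recloses to the more stable trans ring, so C2 becomes S under thermodynamic control while C3 takes no part. Ring B passes through the same equilibrium but is already trans. Cold, dilute conditions keep loss of the C3 proton from the open cation in check.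

Step 13
Reactants: 21 (2S,3S)-6-(benzyloxy)-2-[4-(benzyloxy)phenyl]-4-bromo-3-(RB)-2,3-dihydro-1-benzofuran; 22 1-(benzyloxy)-4-ethynylbenzene
Product: 23 (2S,3S)-6-(benzyloxy)-2-[4-(benzyloxy)phenyl]-4-{[4-(benzyloxy)phenyl]ethynyl}-3-(RB)-2,3-dihydro-1-benzofuran
Conditions: PdCl2(MeCN)2 (cat.), XPhos, Cs2CO3, MeCN/THF, 80 °C
Reagents that add atoms: none
Why: Copper-free Sonogashira coupling; the bulky electron-rich biarylphosphine lets zerovalent palladium insert into the hindered C4–Br bond, which is meta to both ring oxygens and so not deactivated by them.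

Step 14
Reactants: 23 (2S,3S)-6-(benzyloxy)-2-[4-(benzyloxy)phenyl]-4-{[4-(benzyloxy)phenyl]ethynyl}-3-(RB)-2,3-dihydro-1-benzofuran
Product: 24 (2S,3S)-6-(benzyloxy)-2-[4-(benzyloxy)phenyl]-4-{(Z)-2-[4-(benzyloxy)phenyl]ethenyl}-3-(RB)-2,3-dihydro-1-benzofuran
Conditions: H2 (1 atm), Pd on CaCO3 poisoned with Pb(OAc)2 (Lindlar catalyst), quinoline, EtOAc, rt
Reagents that add atoms: none
Why: Lindlar semi-hydrogenation: syn delivery of hydrogen to the alkyne on the poisoned surface gives the Z-alkene. This catalyst does not cleave benzyl ethers or the benzylic C–O bonds of the two dihydrofurans.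

Step 15
Reactants: 24 (2S,3S)-6-(benzyloxy)-2-[4-(benzyloxy)phenyl]-4-{(Z)-2-[4-(benzyloxy)phenyl]ethenyl}-3-(RB)-2,3-dihydro-1-benzofuran
Product: 25 (2R,3R)-3-(3,5-dihydroxyphenyl)-5-{(2S,3S)-6-hydroxy-2-(4-hydroxyphenyl)-4-[(Z)-2-(4-hydroxyphenyl)ethenyl]-2,3-dihydro-1-benzofuran-3-yl}-2-(4-hydroxyphenyl)-2,3-dihydro-1-benzofuran-7-ol (target)
Conditions: BCl3, C6HMe5, CH2Cl2, −78 °C; then MeOH
Reagents that add atoms: none
Why: Lewis-acid debenzylation with a cation scavenger: BCl3 cleaves the aryl benzyl ethers at −78 °C and pentamethylbenzene captures each benzyl cation before it can alkylate a phenol or generate acid that would attack the olefin. The reaction type is established for polyphenols containing trans-2,3-diaryldihydrobenzofurans, whose ring C–O bonds survive at this temperature.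

## Compound list

1 | methyl 3-bromo-4-fluorobenzoate | COC(=O)c1ccc(F)c(Br)c1 | starting material
2 | methyl 3-bromo-4-fluoro-5-(4,4,5,5-tetramethyl-1,3,2-dioxaborolan-2-yl)benzoate | COC(=O)c1cc(Br)c(F)c(c1)B1OC(C)(C)C(C)(C)O1 | intermediate (not isolated)
3 | methyl 3-bromo-4-fluoro-5-hydroxybenzoate | COC(=O)c1cc(O)c(F)c(Br)c1 | intermediate
4 | methyl 3-(benzyloxy)-5-bromo-4-fluorobenzoate | COC(=O)c1cc(OCc2ccccc2)c(F)c(Br)c1 | intermediate
5 | 1-[4-(benzyloxy)phenyl]ethan-1-one | CC(=O)c1ccc(OCc2ccccc2)cc1 | starting material
6 | 1,3-bis(benzyloxy)-5-bromobenzene | Brc1cc(OCc2ccccc2)cc(OCc2ccccc2)c1 | starting material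
7 | 1-[4-(benzyloxy)phenyl]-2-[3,5-bis(benzyloxy)phenyl]ethan-1-one | O=C(Cc1cc(OCc2ccccc2)cc(OCc2ccccc2)c1)c1ccc(OCc2ccccc2)cc1 | intermediate
8 | methyl 3-(benzyloxy)-5-{1-[3,5-bis(benzyloxy)phenyl]-2-[4-(benzyloxy)phenyl]-2-oxoethyl}-4-fluorobenzoate (racemate, alpha-centre labile) | COC(=O)c1cc(OCc2ccccc2)c(F)c(c1)C(c1cc(OCc2ccccc2)cc(OCc2ccccc2)c1)C(=O)c1ccc(OCc2ccccc2)cc1 | intermediate
9 | methyl 3-(benzyloxy)-5-{(1R,2R)-1-[3,5-bis(benzyloxy)phenyl]-2-[4-(benzyloxy)phenyl]-2-hydroxyethyl}-4-fluorobenzoate | COC(=O)c1cc(OCc2ccccc2)c(F)c(c1)[C@@H](c1cc(OCc2ccccc2)cc(OCc2ccccc2)c1)[C@H](c1ccc(OCc2ccccc2)cc1)O | intermediate (not isolated)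
10 | methyl (2R,3R)-7-(benzyloxy)-3-[3,5-bis(benzyloxy)phenyl]-2-[4-(benzyloxy)phenyl]-2,3-dihydro-1-benzofuran-5-carboxylate | COC(=O)c1cc(OCc2ccccc2)c2c(c1)[C@@H](c1cc(OCc3ccccc3)cc(OCc3ccccc3)c1)[C@H](c1ccc(OCc3ccccc3)cc1)O2 | intermediate
11 | (2R,3R)-7-(benzyloxy)-3-[3,5-bis(benzyloxy)phenyl]-2-[4-(benzyloxy)phenyl]-N-methoxy-N-methyl-2,3-dihydro-1-benzofuran-5-carboxamide | CON(C)C(=O)c1cc(OCc2ccccc2)c2c(c1)[C@@H](c1cc(OCc3ccccc3)cc(OCc3ccccc3)c1)[C@H](c1ccc(OCc3ccccc3)cc1)O2 | intermediate
12 | 3-bromo-5-fluorophenol | Oc1cc(F)cc(Br)c1 | starting material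
13 | 1-(benzyloxy)-3-bromo-5-fluorobenzene | Fc1cc(Br)cc(OCc2ccccc2)c1 | intermediate
14 | [4-(benzyloxy)-2-bromo-6-fluorophenyl]lithium | [Li]c1c(F)cc(OCc2ccccc2)cc1Br | intermediate (not isolated)
15 | [4-(benzyloxy)-2-bromo-6-fluorophenyl](RB)methanone | O=C(c1c(F)cc(OCc2ccccc2)cc1Br)c1cc(OCc2ccccc2)c2c(c1)[C@@H](c1cc(OCc3ccccc3)cc(OCc3ccccc3)c1)[C@H](c1ccc(OCc3ccccc3)cc1)O2 | intermediate
16 | [4-(benzyloxy)phenyl]methanol | OCc1ccc(OCc2ccccc2)cc1 | starting material
17 | [4-(benzyloxy)-2-{[4-(benzyloxy)phenyl]methoxy}-6-bromophenyl](RB)methanone | O=C(c1c(OCc2ccc(OCc3ccccc3)cc2)cc(OCc2ccccc2)cc1Br)c1cc(OCc2ccccc2)c2c(c1)[C@@H](c1cc(OCc3ccccc3)cc(OCc3ccccc3)c1)[C@H](c1ccc(OCc3ccccc3)cc1)O2 | intermediate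
18 | hydrazone of 17 (E/Z mixture) | NN=C(c1c(OCc2ccc(OCc3ccccc3)cc2)cc(OCc2ccccc2)cc1Br)c1cc(OCc2ccccc2)c2c(c1)[C@@H](c1cc(OCc3ccccc3)cc(OCc3ccccc3)c1)[C@H](c1ccc(OCc3ccccc3)cc1)O2 | intermediate
19 | diazo compound from 18, [4-(benzyloxy)-2-{[4-(benzyloxy)phenyl]methoxy}-6-bromophenyl](RB)diazomethane | [N-]=[N+]=C(c1c(OCc2ccc(OCc3ccccc3)cc2)cc(OCc2ccccc2)cc1Br)c1cc(OCc2ccccc2)c2c(c1)[C@@H](c1cc(OCc3ccccc3)cc(OCc3ccccc3)c1)[C@H](c1ccc(OCc3ccccc3)cc1)O2 | intermediate (not isolated)
20 | (2R,3S)-6-(benzyloxy)-2-[4-(benzyloxy)phenyl]-4-bromo-3-(RB)-2,3-dihydro-1-benzofuran (ring A cis) | Brc1cc(OCc2ccccc2)cc2c1[C@H](c1cc(OCc3ccccc3)c3c(c1)[C@@H](c1cc(OCc4ccccc4)cc(OCc4ccccc4)c1)[C@H](c1ccc(OCc4ccccc4)cc1)O3)[C@H](c1ccc(OCc3ccccc3)cc1)O2 | intermediate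
21 | (2S,3S)-6-(benzyloxy)-2-[4-(benzyloxy)phenyl]-4-bromo-3-(RB)-2,3-dihydro-1-benzofuran (ring A trans) | Brc1cc(OCc2ccccc2)cc2c1[C@H](c1cc(OCc3ccccc3)c3c(c1)[C@@H](c1cc(OCc4ccccc4)cc(OCc4ccccc4)c1)[C@H](c1ccc(OCc4ccccc4)cc1)O3)[C@@H](c1ccc(OCc3ccccc3)cc1)O2 | intermediate
22 | 1-(benzyloxy)-4-ethynylbenzene | C#Cc1ccc(OCc2ccccc2)cc1 | starting material
23 | (2S,3S)-6-(benzyloxy)-2-[4-(benzyloxy)phenyl]-4-{[4-(benzyloxy)phenyl]ethynyl}-3-(RB)-2,3-dihydro-1-benzofuran | C(c1ccccc1)Oc1ccc(C#Cc2cc(OCc3ccccc3)cc3c2[C@H](c2cc(OCc4ccccc4)c4c(c2)[C@@H](c2cc(OCc5ccccc5)cc(OCc5ccccc5)c2)[C@H](c2ccc(OCc5ccccc5)cc2)O4)[C@@H](c2ccc(OCc4ccccc4)cc2)O3)cc1 | intermediate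
24 | (2S,3S)-6-(benzyloxy)-2-[4-(benzyloxy)phenyl]-4-{(Z)-2-[4-(benzyloxy)phenyl]ethenyl}-3-(RB)-2,3-dihydro-1-benzofuran | C(c1ccccc1)Oc1ccc(/C=C\c2cc(OCc3ccccc3)cc3c2[C@H](c2cc(OCc4ccccc4)c4c(c2)[C@@H](c2cc(OCc5ccccc5)cc(OCc5ccccc5)c2)[C@H](c2ccc(OCc5ccccc5)cc2)O4)[C@@H](c2ccc(OCc4ccccc4)cc2)O3)cc1 | intermediate
25 | (2R,3R)-3-(3,5-dihydroxyphenyl)-5-{(2S,3S)-6-hydroxy-2-(4-hydroxyphenyl)-4-[(Z)-2-(4-hydroxyphenyl)ethenyl]-2,3-dihydro-1-benzofuran-3-yl}-2-(4-hydroxyphenyl)-2,3-dihydro-1-benzofuran-7-ol | Oc1ccc(/C=C\c2cc(O)cc3c2[C@H](c2cc(O)c4c(c2)[C@@H](c2cc(O)cc(O)c2)[C@H](c2ccc(O)cc2)O4)[C@@H](c2ccc(O)cc2)O3)cc1 | target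

## Step count and least certain steps

Total: 15 steps. Longest linear sequence: 13 steps (1 to 25 through steps 1, 2, 4, 5, 6 and 8 to 15); steps 3 and 7 prepare the side branches 7 and 13.

**Step 5 (key step).** The hydride transfer may tell the two alpha-aryl groups apart only weakly, or in the sense opposite to the Felkin–Anh prediction, so that the ring closes partly or mainly cis. Reduction of a ketone shielded by three aryl groups may also be slow. Weak discrimination costs material but not configuration, because the cis and trans esters are separable diastereomers. A reversed preference is answered by relaying the stereochemistry the other way.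
- Fallback: starting from 8, RuCl[(S,S)-TsDPEN](p-cymene) under the same conditions should give methyl 3-(benzyloxy)-5-{(1R,2S)-1-[3,5-bis(benzyloxy)phenyl]-2-[4-(benzyloxy)phenyl]-2-hydroxyethyl}-4-fluorobenzoate F1, in which C3' is already R. K2CO3 in DMSO closes it to the cis ester methyl (2S,3R)-7-(benzyloxy)-3-[3,5-bis(benzyloxy)phenyl]-2-[4-(benzyloxy)phenyl]-2,3-dihydro-1-benzofuran-5-carboxylate F2. CF3CO2H in CH2Cl2 then equilibrates C2' through the benzylic cation to the trans ring, which is 10. C2' is thus set by thermodynamics and no longer by the catalyst.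

**Step 4.** The enolate of 7, or the enolate of the product, may attack the activated C–F carbon instead of waiting for palladium; the product enolate could close a 2,3-diarylbenzofuran by displacing the fluoride. Reductive elimination to a triarylated carbon may also be sluggish.
- Fallback: starting from 7, Me3SiCl, NEt3 and NaI in MeCN give the silyl enol ether (Z)-{1-[4-(benzyloxy)phenyl]-2-[3,5-bis(benzyloxy)phenyl]ethenyl}oxy(trimethyl)silane F3. This is coupled with 4 using Pd(OAc)2, P(t-Bu)3 and Bu3SnF in toluene. No free alkali enolate is present, and the route is rejoined at 8.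

**Step 10.** Condensation at a carbonyl flanked by bromine and the benzylic ether may stall, or may need temperatures at which hydrazine starts to attack the aryl bromide.
- Fallback: starting from 17, Lawesson's reagent in hot toluene gives the thioketone [4-(benzyloxy)-2-{[4-(benzyloxy)phenyl]methoxy}-6-bromophenyl](RB)methanethione F4. Its C=S group reacts with hydrazine hydrate at room temperature with loss of H2S, returning to the route at 18.

**Step 11.** The carbene sits on an aryl ring twisted by two ortho substituents. Formation of the rhodium carbene may be slow enough for azine formation to compete, and the asymmetric induction may fall short of what is known for singly ortho-substituted precursors.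
- Fallback: the diazo compound 19, prepared as in step 11 but without rhodium, is decomposed thermally in toluene. The free diarylcarbene abstracts the neighbouring benzylic hydrogen and the biradical recombines to ring A. This gives 20 together with the other cis isomer, (2S,3R)-6-(benzyloxy)-2-[4-(benzyloxy)phenyl]-4-bromo-3-(RB)-2,3-dihydro-1-benzofuran F5. Treatment as in step 12 converts the mixture into 21 and (2R,3R)-6-(benzyloxy)-2-[4-(benzyloxy)phenyl]-4-bromo-3-(RB)-2,3-dihydro-1-benzofuran F6. These are diastereomers because ring B is fixed, so they are separated by chromatography, and the route is rejoined at 21.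

**Step 15.** Traces of acid or the Lewis acid itself may isomerise the Z-olefin or let the protonated styryl group alkylate a neighbouring arene, and removal of seven benzyl groups may stop short.
- Fallback: the order of the last two operations is exchanged. Starting from 23, BCl3 and C6HMe5 at −78 °C give the alkyne heptaphenol (2R,3R)-3-(3,5-dihydroxyphenyl)-5-{(2S,3S)-6-hydroxy-2-(4-hydroxyphenyl)-4-[(4-hydroxyphenyl)ethynyl]-2,3-dihydro-1-benzofuran-3-yl}-2-(4-hydroxyphenyl)-2,3-dihydro-1-benzofuran-7-ol F7. Semi-hydrogenation over Pd on CaCO3 poisoned with Pb(OAc)2 with quinoline in EtOAc/MeOH then gives 25 directly, so the olefin never meets a Lewis acid.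

## Further compounds

F1 | step 5 | methyl 3-(benzyloxy)-5-{(1R,2S)-1-[3,5-bis(benzyloxy)phenyl]-2-[4-(benzyloxy)phenyl]-2-hydroxyethyl}-4-fluorobenzoate | COC(=O)c1cc(OCc2ccccc2)c(F)c(c1)[C@@H](c1cc(OCc2ccccc2)cc(OCc2ccccc2)c1)[C@@H](c1ccc(OCc2ccccc2)cc1)O
F2 | step 5 | methyl (2S,3R)-7-(benzyloxy)-3-[3,5-bis(benzyloxy)phenyl]-2-[4-(benzyloxy)phenyl]-2,3-dihydro-1-benzofuran-5-carboxylate | COC(=O)c1cc(OCc2ccccc2)c2c(c1)[C@@H](c1cc(OCc3ccccc3)cc(OCc3ccccc3)c1)[C@@H](c1ccc(OCc3ccccc3)cc1)O2
F3 | step 4 | (Z)-{1-[4-(benzyloxy)phenyl]-2-[3,5-bis(benzyloxy)phenyl]ethenyl}oxy(trimethyl)silane | C[Si](C)(C)O/C(c1ccc(OCc2ccccc2)cc1)=C\c1cc(OCc2ccccc2)cc(OCc2ccccc2)c1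
F4 | step 10 | [4-(benzyloxy)-2-{[4-(benzyloxy)phenyl]methoxy}-6-bromophenyl](RB)methanethione | S=C(c1c(OCc2ccc(OCc3ccccc3)cc2)cc(OCc2ccccc2)cc1Br)c1cc(OCc2ccccc2)c2c(c1)[C@@H](c1cc(OCc3ccccc3)cc(OCc3ccccc3)c1)[C@H](c1ccc(OCc3ccccc3)cc1)O2
F5 | step 11 | (2S,3R)-6-(benzyloxy)-2-[4-(benzyloxy)phenyl]-4-bromo-3-(RB)-2,3-dihydro-1-benzofuran | Brc1cc(OCc2ccccc2)cc2c1[C@@H](c1cc(OCc3ccccc3)c3c(c1)[C@@H](c1cc(OCc4ccccc4)cc(OCc4ccccc4)c1)[C@H](c1ccc(OCc4ccccc4)cc1)O3)[C@@H](c1ccc(OCc3ccccc3)cc1)O2
F6 | step 11 | (2R,3R)-6-(benzyloxy)-2-[4-(benzyloxy)phenyl]-4-bromo-3-(RB)-2,3-dihydro-1-benzofuran | Brc1cc(OCc2ccccc2)cc2c1[C@@H](c1cc(OCc3ccccc3)c3c(c1)[C@@H](c1cc(OCc4ccccc4)cc(OCc4ccccc4)c1)[C@H](c1ccc(OCc4ccccc4)cc1)O3)[C@H](c1ccc(OCc3ccccc3)cc1)O2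
F7 | step 15 | (2R,3R)-3-(3,5-dihydroxyphenyl)-5-{(2S,3S)-6-hydroxy-2-(4-hydroxyphenyl)-4-[(4-hydroxyphenyl)ethynyl]-2,3-dihydro-1-benzofuran-3-yl}-2-(4-hydroxyphenyl)-2,3-dihydro-1-benzofuran-7-ol | Oc1ccc(C#Cc2cc(O)cc3c2[C@H](c2cc(O)c4c(c2)[C@@H](c2cc(O)cc(O)c2)[C@H](c2ccc(O)cc2)O4)[C@@H](c2ccc(O)cc2)O3)cc1
A1 | alternative 1 | 3-[(4-methoxyphenyl)ethynyl]cyclobut-2-en-1-one carrying at C4 the 2-[(tert-butyldimethylsilyl)oxy]-2-(4-methoxyphenyl)-1-[(2R,3R)-3-(3,5-dimethoxyphenyl)-7-methoxy-2-(4-methoxyphenyl)-2,3-dihydro-1-benzofuran-5-yl]ethyl side chain (side-chain configuration as in A3; ring C4 unspecified) | COc1ccc(C#CC2=CC(=O)C2[C@H](c2cc(OC)c3c(c2)[C@@H](c2cc(OC)cc(OC)c2)[C@H](c2ccc(OC)cc2)O3)[C@@H](c2ccc(OC)cc2)O[Si](C)(C)C(C)(C)C)cc1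
A2 | alternative 1 | (triisopropylsiloxy)ethyne | C#CO[Si](C(C)C)(C(C)C)C(C)C
A3 | alternative 1 | ring A phenol from the benzannulation, with arylethynyl group, triisopropylsilyl ether and the C3/C2 side chain in place | COc1ccc(C#Cc2cc(O[Si](C(C)C)(C(C)C)C(C)C)cc(O)c2[C@H](c2cc(OC)c3c(c2)[C@@H](c2cc(OC)cc(OC)c2)[C@H](c2ccc(OC)cc2)O3)[C@@H](c2ccc(OC)cc2)O[Si](C)(C)C(C)(C)C)cc1
A4 | alternative 2 | (2R)-5-chloro-3-diazo-7-methoxy-2-(4-methoxyphenyl)-2,3-dihydro-4H-chromen-4-one | COc1cc(Cl)c2C(=O)C(=[N+]=[N-])[C@@H](c3ccc(OC)cc3)Oc2c1
A5 | alternative 2 | methyl (2S,3S)-4-chloro-6-methoxy-2-(4-methoxyphenyl)-2,3-dihydro-1-benzofuran-3-carboxylate | Clc1cc(OC)cc2c1[C@H](C(=O)OC)[C@@H](c1ccc(OC)cc1)O2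
A6 | alternative 3 | methyl 7-[(2R,3R)-5-bromo-7-methoxy-2-(4-methoxyphenyl)-2,3-dihydro-1-benzofuran-3-yl]-3,5,7-trioxoheptanoate | Brc1cc(OC)c2c(c1)[C@@H](C(=O)CC(=O)CC(=O)CC(=O)OC)[C@H](c1ccc(OC)cc1)O2
A7 | alternative 3 | methyl 2-[(2R,3R)-5-bromo-7-methoxy-2-(4-methoxyphenyl)-2,3-dihydro-1-benzofuran-3-yl]-4,6-dihydroxybenzoate | Brc1cc(OC)c2c(c1)[C@@H](c1cc(O)cc(O)c1C(=O)OC)[C@H](c1ccc(OC)cc1)O2
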